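The numbers in the tables stem from a simulated flask from invented constants, noise included.

common to all: free monomer 2.4 M

| run | pre-initiator | remark | time |
|---|---|---|---|
| north-west | 3.5 mM | run made earlier |  |
| south-west | 10 mM | run made earlier |  |
| east | 17 mM | run made earlier |  |
| green | 4.8 mM |  | 3.0 h |
| blue | 20 mM |  | 3.0 h |

| run | time / min | monomer in chains / % | free monomer / % |
|---|---|---|---|
| north-west | 8.00 | 0 | 102 |
| north-west | 15.0 | 10 | 92 |
| north-west | 25.0 | 18 | 84 |
| north-west | 50.0 | 41 | 62 |
| north-west | 90.0 | 66 | 32 |
| south-west | 8.00 | 5 | 92 |
| south-west | 15.0 | 18 | 82 |
| south-west | 25.0 | 39 | 61 |
| south-west | 50.0 | 75 | 26 |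
| south-west | 90.0 | 96 | 3 |
| east | 20.0 | 43 | 58 |
| east | 40.0 | 79 | 19 |
| east | 50.0 | 87 | 13 |
| east | 80.0 | 98 | 0 |
| east | 90.0 | 98 | 0 |

(scatter of a reading: 1.5 percentage points)

- the average divides the monomer in chains by the number of chains begun, living and dead together
- the numbers in the tables scatter with a standard deviation of 1.5 percentage points
- the earlier runs do not show the number of chains; that part of a forecast is a guess

- which of the two ends with the longer chains by the average number of monomer units in a chain (chains begun, living or dead) ("neither" if they lie within 10%) (green / blue / neither)
- average number of monomer units in a chain (chains begun, living or dead) at the end, green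
- average number of monomer units in a chain (chains begun, living or dead) at the end, blue

At early times the north-west run held 0% of monomer in chains at 8.00 min, and the slope of ln c(free monomer) then rose from 0.0121 /min between 25.0 min and 50.0 min to 0.0165 /min between 50.0 min and 90.0 min, which I took as chains still being begun from the pre-initiator while those already begun consumed free monomer in a pseudo-first-order decay of c(free monomer). If each pre-initiator begins one chain, the length at full use of the free monomer is the charge ratio, c(free monomer)/c(pre-initiator), the monomer units per pre-initiator charged: 500 for green and 120 for blue, so it puts green ahead.

I then tested whether that one number was enough, reading the slope of ln c(free monomer) as a count of growing chains. Between 50.0 min and 90.0 min the north-west run gave 0.0165 /min, and between 20.0 min and 40.0 min the east run gave 0.0558 /min, so the slopes stood at a factor of 3.38, less than the factor of 4.86 between their charges. The east run therefore seemed to make chains from a share of about 0.695 of its pre-initiator, counted against the north-west run and carrying the scatter of the readings. Dividing blue's charge ratio by that share, I reckoned about 173, while green, charged close to the north-west run, I left near its ratio.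

The forecast named green, with 490 and 120, on the ground “If each pre-initiator starts one chain”, which differs from my reckoning for blue.

The flask gave green as the longer, with 512 for green and 171 for blue.

    free monomer + initiator → living end + monomer in chains (k = 0.00190 /M/s)
    free monomer + living end → monomer in chains + living end, rate k2*[living end]*[free monomer] (k = 0.0840 /M/s)
    pre-initiator ⇌ initiator (K = 0.260, k = 0.00390 /s)

Blue's 171 is its charge ratio 120 divided by a share of 0.702. The neighbouring flask is blue with 0.050 M of pre-initiator, so its charge ratio is 48.0, and at blue's share that reckons to 68.5. The neighbouring flask gave 94.6, a share of 0.507, with 0.0254 M of living end and 39.1% of its pre-initiator still there at 3.00 h.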